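The slowness of the oak run is what two chemists dispute: at 102 °C with 150 mM of solid substrate it makes target at about 14.5 mM h⁻¹ over its first 4.00 h.

| flask | solid substrate | coupling partner | temperature | remark | time |
|---|---|---|---|---|---|
| maple | 26 mM | 2.5 equiv | 80 °C | run made earlier |  |
| oak | 150 mM | 2.5 equiv | 102 °C | run made earlier |  |
| zeta | 23 mM | 2.50 equiv | 110 °C |  | 20 h |
| beta | 100 mM | 2.50 equiv | 70 °C |  | 20 h |
| eta | 100 mM | 2.50 equiv | 110 °C |  | 20 h |
| delta | 23 mM | 2.50 equiv | 70 °C |  | 20 h |

| run | time / h | target / % |
|---|---|---|
| maple | 6.00 | 65.5 |
| maple | 20.0 | 96.8 |
| maple | 25.0 | 97.5 |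
| maple | 40.0 | 99.8 |
| maple | 72.0 | 100.3 |
| oak | 1.33 | 14.1 |
| oak | 4.00 | 38.6 |
| oak | 6.00 | 56.7 |
| oak | 10.0 | 83.8 |
| oak | 15.0 | 97.9 |

(standard deviation of a reading: 0.5 percentage points)

1. ranking by amount of target, in percent of the solid substrate charged, from high to low, at 20 h (zeta / beta / eta / delta)
2. the amount of target, in percent of the solid substrate charged of the flask you put first, at 20 h
3. the amount of target, in percent of the solid substrate charged of the flask you put last, at 20 h

- at the start none of the solid substrate is in solution
- what has only dissolved of solid substrate counts as not reacted
- a reading or a percentage of target counts all its forms, free or not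

The first chemist reads a first-order loss of substrate, whatever the [coupling partner], with a steady rate while solid remains. Maple's first reading gives 0.177 h⁻¹ and oak's tail 0.409 h⁻¹, and that chemist credits the difference to temperature.

The second chemist, whose reckoning this is, lets the constant follow [coupling partner]. Maple was charged 65.0 mM, so if oak's hotter flask is at least as fast per unit of partner, its tail needs no more than 150 mM. Yet charge minus target leaves 249 mM at 10.0 h, which is more, so I read partner as disappearing by another route. That gap gives the partner clock, the rough longest half-life of coupling partner in hot oak, 13.6 h.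

At 70 °C, beta has 4.35 times delta's [coupling partner]. Scaling the 2 mM/h low end of the forecast's slurry rate by that factor compares with the 5.00 mM h⁻¹ beta needs, so I put beta above delta. Eta's feed at oak's pace takes 6.91 h, half of a clock that I expect to be shorter at 110 °C, so I expect eta to lose rank.

The forecast, the first chemist's number, says zeta > eta > delta > beta, with 99.8% on top and 45% last, on the ground that “Beta stays slurry-limited”.

The flask gives beta > zeta > delta > eta, from 98.1% down to 83.7%, with beta at 98.1%. The first view keeps delta, where its 88% stands against 86.9%.

    dissolved substrate + coupling partner → target (k = 0.388 M⁻¹ min⁻¹, Ea = 60.0 kJ mol⁻¹)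
    solid substrate ⇌ dissolved substrate, rate k2*(cs2 - [dissolved substrate]) while solid is left; crystals form when [dissolved substrate] > cs2 (solubility = 17.0 mM, k = 0.0193 min⁻¹)
    solid product ⇌ target, rate k3*(cs3 - [target]) while solid is left; crystals form when [target] > cs3 (solubility = 5.90 mM, k = 0.209 min⁻¹)
    coupling partner → side product (k = 0.00390 min⁻¹, Ea = 126 kJ mol⁻¹)
    (constants at 110 °C)

In eta at 1.85 h, coupling partner goes to side product 2.4 times as fast as to target, and half of that step's turnover up to 20 h is done by 1.85 h, earlier than the partner clock reckoned for oak. By 20.0 h, eta holds 0% of its coupling partner and 16.3% as dissolved substrate.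

For a neighbour of eta, the same flask with 250 mM of solid substrate, oak's pace needs 17.2 h, longer than the clock, so solid should outlast the partner. It does: coupling partner, charged in excess, becomes the limiting reagent, with 0.00805% of it left at 20.0 h, 37.0% left as solid substrate and 56.2% as target.

(Readings and results were generated by integration for substances that don't exist, and the scatter is random.)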